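# Total synthesis proposal for CNP0225182.1 by spirocyclizing vinylogous Mukaiyama aldol closure of ring A

Atom numbers are those of the ent-kaurane skeleton: ring A is C1–C5 and C10; the lactone is C10, C20, O, C7, C8, C9; ring C is C8, C9, C11–C14; ring D is C8, C14, C13, C16, C15; C17 is the methylene carbon and C6 the hydroxymethyl carbon. Compound numbers are those of the steps and of the compound list. PMB = 4-methoxybenzyl, TBS = tert-butyldimethylsilyl.

## Analysis of the target

The target is a 6,7-seco-ent-kauranoid of the spirolactone type. Ring A is spiro-fused at C10 to a δ-lactone, which is cis-fused through C8–C9 to ring C. Rings C and D form a bicyclo[3.2.1]octane that carries the 15-oxo-16-methylene unit. There are eight stereocentres (1S,5R,8R,9S,10R,11S,13S,14R), two of them quaternary (C8, C10). On ring A the C6 hydroxymethyl group and C20 are cis and the C1 acetate is equatorial and cis to C20. On ring C the C11 and C14 hydroxyl groups lie on the face that carries the C15–C16 bridge, and C11–OH is axial. The sensitive groups are the α-methylene cyclopentanone (a Michael acceptor), the C14 hydroxyl, which is β to both the C15 ketone and the C7 lactone carbonyl (retro-aldol under base), and the C1 acetate next to free hydroxyl groups; the last steps therefore have to be neutral or acidic. The main difficulties are the adjacent C5/C10 pair with the spiro quaternary centre, the quaternary C8, and the regiochemistry of ring D closure. The strategy rests on one feature: once C8=C9 is unsaturated, C10 is the γ-carbon of the C7 lactone carbonyl, and C1 carries oxygen, so the C1–C10 bond is a vinylogous aldol bond that can close ring A onto a preformed lactone.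

## Retrosynthetic reasoning

**Protecting groups and C17.** The three silyl ethers of 35 (C6, C11, C14) are removed last under acidic fluoride conditions, because the free C14 hydroxyl and the enone would not survive base. The C16=C17 bond is cut next, back to ketone 32; the methylene ketone is the most reactive group of the molecule and is therefore made as late as possible, from the only enolisable position of 32.

**Ring D (C13–C16).** Cutting C13–C16 of 32 leads to bromoketone 31 and from there to methyl ketone 29. In the forward sense a C16 radical closes onto C12=C13 from the face that carries the C8 acyl group. This cut is chosen because the acetyl group that activates the dienophile already holds C15 and C16, and the alkene left by the cycloaddition is the acceptor.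

**Ring C (C9–C11 and C8–C14).** Cyclohexene 29 is opened by a retro-Diels–Alder cut into dienophile 25 and the symmetrical diene 28. The diene delivers C11–C14 with both oxygens, so there is no regiochemical issue. The forward reaction has to create quaternary C8 and four stereocentres, which requires addition to the lactone face next to C1 with the acetyl group endo. Diene 28 comes from diacetate 26.

**C8–C15.** The acetyl group of 25 is removed back to lactone 21 and aldehyde 22. The forward reaction is a selenolate Michael addition/aldol/elimination sequence followed by oxidation of 24, which turns the plain unsaturated lactone into a doubly activated dienophile.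

**Ring A (C1–C10), the key cut.** Acetate 21 comes from alcohol 20, and 20 is cut between C1 and C10 to the silyloxypyran aldehyde 19, made in the flask from lactone aldehyde 18. This cut removes ring A, the quaternary centre and two stereocentres in one step and leaves an open-chain precursor with a single stereocentre (C5). The forward reaction must be γ-selective and must place C20 cis to C6 and the C1 oxygen equatorial.

**Lactone (C9=C10 and the C20–O ester bond).** Lactone 18 is opened at its ring alkene by a retro-metathesis to diene ester 17, which is the ester of allylic alcohol 15 with acid 16. All three lactone carbons C7–C9 come from 16.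

**Chain C1–C6 and the C5 stereocentre.** Alcohol 15 is traced back through 14, 13 and 12 to ketol 10. The C1–C6 bond of the six-membered ring of 10 is the one cleaved in the forward direction, so enone 3 supplies all six carbons C1–C6 with the gem-dimethyl group in place. Ketol 10 comes from the regiodefined enol ether 7, and 7 from an asymmetric conjugate addition of the alkenyl unit of bromide 2 (C10, C20) to 3, which sets C5. Bromide 2 is the PMB ether of 1.

## Alternatives that were turned down

**Alternative 1:** The C5–C10 bond is made by a [3,3] sigmatropic shift in which the enol ether is part of a six-membered oxygen heterocycle. On heating, the ring O–C2 bond breaks as C5–C10 forms, and the heterocycle becomes ring A. The product is cyclohexene carbaldehyde A1, with C6 as the aldehyde, a C1=C2 alkene, and quaternary C10 carrying two one-carbon groups that must become C20 and C9.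
- For it: the shift is concerted and little affected by congestion, so the quaternary centre is formed reliably. The C5/C10 relationship follows from alkene geometry and the geometry of the transition state, and a single carbinol centre supplies the chirality. On the certainty of forming C10 and of the C5/C10 relationship it is stronger than the chosen route, where that relationship rests on a conformational preference.
- Against it: A1 has no oxygen at C1. It would have to be introduced onto C1=C2 next to the quaternary centre with regio- and stereocontrol. The lactone and C8 are absent, and both C10 substituents need redox changes and chain extension before a compound equivalent to 21 is reached. The ring-constrained transition state needs forcing conditions.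
- What the chosen strategy offers instead: the C1 oxygen, ring A, C10 and the complete unsaturated lactone in one step from a precursor nine steps from purchased material.

**Alternative 2:** Ring D is made by a [2+2] photocycloaddition of propadiene A3 to a ring C enone (C13 ketone, C14 silyloxy, C8 as the β-carbon carrying the lactone carbonyl). This forms C8–C15 and C14–C16 and gives the cis-fused methylenecyclobutane A2. A later 1,2-shift of C16 from C14 to C13 expands the four-membered ring to ring D.
- For it: quaternary C8 is made under neutral conditions, the head-to-head regiochemistry is the normal one, the methylene group arrives with the three carbons, and the strain-driven ring expansion cannot give a bicyclo[2.2.2]octane. On ring D regiochemistry it is stronger than the radical closure chosen here.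
- Against it: after the shift C14 is a ketone and C15 a methylene, so a stereoselective C14 reduction and an allylic oxidation at C15 remain. The C13 ketone must first be reduced and activated with the correct alignment. Both faces of the lactone-fused enone are substituted. The enone precursor needs ring C with three differentiated oxygens. The least predictable step falls late, on advanced material.
- What the chosen strategy offers instead: its most uncertain step is step 10, on simple material, and both ring C oxygens come from one cycloaddition.

**Alternative 3:** C13–C16 is made by an intramolecular Rauhut–Currier reaction. Tributylphosphane A5 adds to C17 of a C8 acryloyl group, the enolate carbon C16 adds to C13 of a ring C enone (C11 ketone), and loss of the phosphane restores C16=C17. The product is the tetracyclic 11-ketone A4.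
- For it: one catalytic step closes ring D and installs the methylene ketone, with unambiguous regiochemistry. It replaces steps 16–18 of the chosen route, so in endgame step economy and ring D regiocontrol it is the stronger plan.
- Against it: the two oxygens that arrive together in 29 would have to be differentiated, with C11 oxidised and C14 kept. The γ-silyloxy enone can eliminate under a nucleophilic catalyst. C9 becomes epimerisable next to the C11 ketone. The acryloyl group cannot be present during the cycloaddition. The C11 ketone of A4 must finally be reduced to the axial alcohol in the presence of the more electrophilic methylene ketone.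
- What the chosen strategy offers instead: C11 stays at the alcohol oxidation level with its configuration fixed by the Diels–Alder reaction, at the cost of two more steps.

Key step: step 10

Assumptions (remarks on the chemistry):
- The enantiomer of the phosphoramidite ligand in step 2 is the one that delivers the alkenyl group to the enone face giving (R)-7; the antipodal ligand is equally available.
- Diacetate 26 is taken as a purchasable compound.
- Ketol 10 is drawn as the trans isomer; its carbinol configuration is lost in step 4, so the cis isomer serves equally.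
- Compounds 23, 24, 33 and 34 are mixtures at the centres left undefined in their SMILES.

## Route

Step 1
Reactants: 1 2-bromoprop-2-en-1-ol
Product: 2 1-{[(2-bromoprop-2-en-1-yl)oxy]methyl}-4-methoxybenzene
Conditions: NaH, PMBCl, n-Bu4NI (cat.), THF/DMF, 0 °C → rt
Reagents that add atoms: 4-methoxybenzyl chloride, COc1ccc(CCl)cc1
Why: Williamson etherification of the primary allylic alkoxide with a benzylic chloride; the vinylic bromide is inert to NaH at this temperature.

Step 2
Reactants: 2 2-bromoallyl PMB ether; 3 4,4-dimethylcyclohex-2-en-1-one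
Product: 7 trimethylsilyl enol ether of (R)-3-{3-[(4-methoxybenzyl)oxy]prop-1-en-2-yl}-4,4-dimethylcyclohexanone (enol double bond toward the substituted carbon), via alkenyllithium 4 (not isolated), via alkenyl(dimethyl)alane 5 (not isolated), via aluminium enolate 6 (not isolated)
Conditions: t-BuLi (2 equiv), Et2O, −78 °C; Me2AlCl, −78 → −30 °C; 3, Cu(O2CC4H3S) (copper thiophene-2-carboxylate, 10 mol%), binaphthol-derived N,N-bis(1-phenylethyl)phosphoramidite (11 mol%), Et2O, −30 °C; then Me3SiOTf, Et3N, −30 → 0 °C
Reagents that add atoms: trimethylsilyl trifluoromethanesulfonate, C[Si](C)(C)OS(=O)(=O)C(F)(F)F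
Why: Copper-catalysed asymmetric conjugate addition of alkenylalanes made from alkenyl bromides is a known way to add 1,1-disubstituted vinyl groups to cyclic enones, and the Lewis-acidic alane helps at the neopentyl β-carbon; the chiral copper complex selects the enone face and sets C5 as (R). O-Silylation of the regiodefined aluminium enolate 6 fixes the enol ether between the future C1 and C6, which later ketone enolisation could not do.

Step 3
Reactants: 7 trimethylsilyl enol ether
Product: 10 (2R,3R)-2-hydroxy-3-{3-[(4-methoxybenzyl)oxy]prop-1-en-2-yl}-4,4-dimethylcyclohexan-1-one, via silyloxy oxirane 8 (not isolated), via 2-(trimethylsilyloxy) ketone 9 (not isolated)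
Conditions: mCPBA, NaHCO3, CH2Cl2, −20 °C; then citric acid, MeOH, rt
Reagents that add atoms: 3-chloroperoxybenzoic acid, OOC(=O)c1cccc(Cl)c1
Why: Rubottom oxidation: the electron-rich enol ether is epoxidised much faster than the 1,1-disubstituted alkene, anti to the neighbouring alkenyl group, and silyl migration followed by methanolysis gives the ketol. The new carbinol centre is lost in the next step.

Step 4
Reactants: 10 ketol
Product: 12 methyl (5R)-5-(hydroxymethyl)-6-{[(4-methoxybenzyl)oxy]methyl}-4,4-dimethylhept-6-enoate, via aldehyde ester 11 (not isolated)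
Conditions: Pb(OAc)4, MeOH/PhH (1:1), 0 °C; filtration through Celite; then NaBH4, MeOH, 0 °C
Reagents that add atoms: methanol, CO
Why: Pb(OAc)4 cleavage of the α-ketol in methanol gives the C6 aldehyde and the C1 methyl ester. The aldehyde is α-vinyl and epimerisable at C5, so it is reduced at once in the same operation; the ester is untouched at 0 °C.

Step 5
Reactants: 12 hydroxy ester
Product: 13 methyl (5R)-5-{[tert-butyl(dimethyl)silyl]oxymethyl}-6-{[(4-methoxybenzyl)oxy]methyl}-4,4-dimethylhept-6-enoate
Conditions: TBSCl, imidazole, DMF, rt
Reagents that add atoms: tert-butyldimethylsilyl chloride, CC(C)(C)[Si](C)(C)Cl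
Why: Standard silylation of a primary alcohol; the TBS group later also provides bulk on the C5 side of the lactone.

Step 6
Reactants: 13 silyl ether ester
Product: 14 (5R)-5-{[tert-butyl(dimethyl)silyl]oxymethyl}-6-{[(4-methoxybenzyl)oxy]methyl}-4,4-dimethylhept-6-enal
Conditions: i-Bu2AlH (1.1 equiv), CH2Cl2, −78 °C; MeOH; aq. KNaC4H4O6
Reagents that add atoms: none
Why: Partial reduction of an unhindered methyl ester through the aluminium hemiacetal, which is stable at −78 °C; silyl and PMB ethers are inert.

Step 7
Reactants: 14 aldehyde
Product: 15 (5R)-5-{[tert-butyl(dimethyl)silyl]oxymethyl}-6-(hydroxymethyl)-4,4-dimethylhept-6-enal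
Conditions: DDQ (1.2 equiv), CH2Cl2/pH 7 phosphate buffer (10:1), 0 °C
Reagents that add atoms: none
Why: Oxidative cleavage of the PMB ether; the aldehyde, the TBS ether and the alkene are stable under buffered conditions.

Step 8
Reactants: 15 allylic alcohol; 16 but-3-enoic acid
Product: 17 (3R)-3-{[tert-butyl(dimethyl)silyl]oxymethyl}-4,4-dimethyl-2-methylidene-7-oxoheptyl but-3-enoate
Conditions: DCC, DMAP (5 mol%), CH2Cl2, −10 → 0 °C
Reagents that add atoms: none
Why: Steglich esterification at low temperature with little DMAP, to keep the but-3-enoate from isomerising into conjugation; the aldehyde does not take part.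

Step 9
Reactants: 17 diene ester
Product: 18 5-[(2R)-1-{[tert-butyl(dimethyl)silyl]oxy}-3,3-dimethyl-6-oxohexan-2-yl]-3,6-dihydro-2H-pyran-2-one
Conditions: second-generation Grubbs catalyst RuCl2(=CHPh)(H2IMes)(PCy3) (5 mol%), 1,4-benzoquinone (10 mol%), CH2Cl2 (5 mM), 40 °C
Reagents that add atoms: none
Why: Ring-closing metathesis: the carbene loads on the monosubstituted alkene and closes onto the 1,1-disubstituted alkene to give the six-membered β,γ-unsaturated lactone with C9=C10. Benzoquinone suppresses hydride-mediated alkene migration, and the aldehyde is tolerated.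

Step 10
Reactants: 18 lactone aldehyde
Product: 20 spirolactone alcohol 11-{[tert-butyl(dimethyl)silyl]oxymethyl}-7-hydroxy-10,10-dimethyl-2-oxaspiro[5.5]undec-4-en-3-one with (1S,5R,10S) configuration in kaurane numbering, via silyloxypyran aldehyde 19 (not isolated)
Conditions: Me3SiOTf (1.2 equiv), Et3N (1.5 equiv), CH2Cl2, −78 °C; then BF3·OEt2 (2.5 equiv), −78 → −40 °C; aq. citric acid, MeOH, 0 °C
Reagents that add atoms: none
Why: Soft enolisation at −78 °C converts the doubly activated C8 methylene (α to the carbonyl and allylic) into the 2-silyloxy-6H-pyran 19; BF3·OEt2 then activates the C1 aldehyde, which is attacked by the γ-carbon C10 in an open transition state, and loss of silicon returns the lactone carbonyl with C8=C9. The closest known reaction types are vinylogous Mukaiyama aldol additions of lactone-derived silyl dienol ethers and silylative aldol cyclisations of lactone aldehydes, here used intramolecularly to make a spiro centre. Ring A closes in a 6-(enolexo)-exo-trig mode through a chair, helped by the gem-dimethyl group. γ-Selectivity is enforced by the tether, since α-attack at C8 would need an eight-membered ring. C10 is controlled by C5: allylic strain keeps H5 near the plane of the dienol ether, eclipsing C9=C10, so C6 lies opposite the incoming C1 and C20 becomes axial and cis to C6. C1 is set by placing the Lewis-acid-bound oxygen equatorial in the chair, away from the axial hydrogens at C3 and C5. The step needs chemoselective silylation of the lactone in the presence of the aldehyde, which rests on the higher acidity of C8–H and the low temperature; any C1 silyl ether formed by silyl transfer is cleaved in the acidic work-up, so both pathways give 20. Compound 19 is never warmed, because 2H-pyrans of this kind can open electrocyclically to dienoates.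

Step 11
Reactants: 20 spirolactone alcohol
Product: 21 C1 acetate of 20
Conditions: Ac2O, DMAP, pyridine, CH2Cl2, rt
Reagents that add atoms: acetic anhydride, CC(=O)OC(C)=O
Why: DMAP-catalysed acetylation of the hindered secondary alcohol. It is done before any basic step because a free C1 alkoxide could undergo a retro-vinylogous aldol reaction.

Step 12
Reactants: 21 unsaturated lactone acetate; 22 acetaldehyde
Product: 24 3-(1-hydroxyethyl) unsaturated lactone (C8 hydroxyethyl derivative of 21; mixture at C15), via selenide aldol 23 (not isolated)
Conditions: PhSeLi (from PhSeH, n-BuLi), THF, −78 °C; 22, −78 °C; AcOH; then 30% H2O2, pyridine, CH2Cl2, 0 °C → rt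
Reagents that add atoms: none
Why: Tandem selenolate Michael addition/aldol reaction (a Morita–Baylis–Hillman-type sequence known for unsaturated lactones): the soft selenolate adds reversibly to C9 and the lactone enolate is trapped by 22 at C8. Oxidation gives the selenoxide, whose syn-elimination can only use H8 because C10 is quaternary, so C8=C9 is restored.

Step 13
Reactants: 24 allylic alcohol
Product: 25 3-acetyl unsaturated lactone (C8 acetyl derivative of 21)
Conditions: Dess–Martin periodinane, NaHCO3, CH2Cl2, 0 °C → rt; used directly
Reagents that add atoms: none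
Why: Buffered, non-nucleophilic oxidation of the secondary allylic alcohol to the ketone gives the doubly activated dienophile; there is no γ-hydrogen, so it cannot isomerise.

Step 14
Reactants: 26 (1E,3E)-buta-1,3-diene-1,4-diyl diacetate
Product: 28 (1E,3E)-1,4-bis{[tert-butyl(dimethyl)silyl]oxy}buta-1,3-diene, via dilithium dienediolate 27 (not isolated)
Conditions: MeLi (4.2 equiv), THF, −78 → 0 °C; then TBSCl, DMPU, −78 °C → rt
Reagents that add atoms: tert-butyldimethylsilyl chloride, CC(C)(C)[Si](C)(C)Cl
Why: Methyllithium cleaves enol acetates to lithium enolates with retention of alkene geometry, and O-silylation of the dienediolate gives the E,E-diene.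

Step 15
Reactants: 25 3-acetyl unsaturated lactone; 28 bis(silyloxy)diene
Product: 29 Diels–Alder adduct: cis-fused cyclohexene with C8 acetyl, C11 and C14 OTBS groups cis to the acetyl group and trans to C7 and C10, and a C12=C13 alkene
Conditions: 28 (2 equiv), 2,6-di-tert-butyl-4-methylphenol (cat.), toluene, 60 °C
Reagents that add atoms: none
Why: Normal-electron-demand Diels–Alder reaction of a doubly activated alkene with a symmetrical electron-rich diene, so no regiochemical question arises. The diene should add to the lactone face next to C1, the other face being blocked by the C6 silyloxymethyl group and the C4 gem-dimethyl unit. With the acetyl group endo and the spiro-lactone ring exo, both siloxy groups end up cis to the acetyl group and C8, C9, C11 and C14 are set as in the target.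

Step 16
Reactants: 29 methyl ketone
Product: 31 bromomethyl ketone (C16 bromide of 29), via trimethylsilyl enol ether 30 (not isolated)
Conditions: LiN(SiMe3)2, Me3SiCl, THF, −78 °C; then NBS, THF, −78 → 0 °C
Reagents that add atoms: N-bromosuccinimide, O=C1CCC(=O)N1Br
Why: C16 is the only enolisable position of the ketone (C8 is quaternary) and is more acidic than the acetate methyl group. Bromination of the silyl enol ether is much faster than reaction at the ring alkene.

Step 17
Reactants: 31 bromomethyl ketone
Product: 32 tetracyclic ketone with ring D closed (C13–C16 bond; C16 methylene; C6, C11 and C14 OTBS)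
Conditions: Bu3SnH (slow addition), AIBN (cat.), PhH, 80 °C
Reagents that add atoms: none
Why: Tin-hydride-mediated 5-exo-trig cyclisation of the C16 α-keto radical onto C13; only the ring C face carrying the axial acyl group can be reached, so C13 is set by the tether. In the reactive conformer the C11 siloxy group is axial on that face and shields C12, which disfavours 6-endo closure, and slow addition of the hydride limits premature reduction.

Step 18
Reactants: 32 tetracyclic ketone
Product: 35 tris-TBS ether of the target (15-oxo-16-methylene compound), via Mannich base 33 (not isolated), via methiodide 34 (not isolated)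
Conditions: LiN(SiMe3)2, THF, −78 °C; CH2=NMe2+ I−, −78 °C → rt; MeI, CH2Cl2, rt; aq. NaHCO3
Reagents that add atoms: dimethylmethyleneiminium iodide, C=[N+](C)C.[I-]
Why: Mannich methylenation through the only possible ketone enolate (C16), followed by quaternisation and β-elimination of trimethylamine to give the exocyclic enone.

Step 19
Reactants: 35 tris-TBS ether
Product: 36 CNP0225182.1 (target)
Conditions: HF·pyridine, pyridine, THF, 0 °C → rt
Reagents that add atoms: none
Why: Acidic fluoride desilylation removes the primary and both secondary TBS groups. No base is present, so the acetate, the methylene ketone and the β-hydroxy ketone should survive.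

## Compound list

1 | 2-bromoprop-2-en-1-ol | OCC(Br)=C | starting material
2 | 1-{[(2-bromoprop-2-en-1-yl)oxy]methyl}-4-methoxybenzene | C=C(Br)COCc1ccc(OC)cc1 | intermediate
3 | 4,4-dimethylcyclohex-2-en-1-one | CC1(C)CCC(=O)C=C1 | starting material
4 | {3-[(4-methoxybenzyl)oxy]prop-1-en-2-yl}lithium | [Li]C(=C)COCc1ccc(OC)cc1 | intermediate
5 | {3-[(4-methoxybenzyl)oxy]prop-1-en-2-yl}dimethylalane | C[Al](C)C(=C)COCc1ccc(OC)cc1 | intermediate
6 | dimethylaluminium enolate of (R)-3-{3-[(4-methoxybenzyl)oxy]prop-1-en-2-yl}-4,4-dimethylcyclohexanone | C[Al](C)OC1=C[C@@H](C(=C)COCc2ccc(OC)cc2)C(C)(C)CC1 | intermediate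
7 | {[(3R)-3-{3-[(4-methoxybenzyl)oxy]prop-1-en-2-yl}-4,4-dimethylcyclohex-1-en-1-yl]oxy}trimethylsilane | C[Si](C)(C)OC1=C[C@@H](C(=C)COCc2ccc(OC)cc2)C(C)(C)CC1 | intermediate
8 | silyloxy oxirane of 7 (epoxide oxygen trans to the alkenyl group) | C[Si](C)(C)O[C@]12CCC(C)(C)[C@H](C(=C)COCc3ccc(OC)cc3)[C@H]1O2 | intermediate
9 | (2R,3R)-3-{3-[(4-methoxybenzyl)oxy]prop-1-en-2-yl}-4,4-dimethyl-2-(trimethylsilyloxy)cyclohexan-1-one | O=C1CCC(C)(C)[C@H](C(=C)COCc2ccc(OC)cc2)[C@H]1O[Si](C)(C)C | intermediate
10 | (2R,3R)-2-hydroxy-3-{3-[(4-methoxybenzyl)oxy]prop-1-en-2-yl}-4,4-dimethylcyclohexan-1-one | O=C1CCC(C)(C)[C@H](C(=C)COCc2ccc(OC)cc2)[C@H]1O | intermediate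
11 | methyl (5R)-5-formyl-6-{[(4-methoxybenzyl)oxy]methyl}-4,4-dimethylhept-6-enoate | COC(=O)CCC(C)(C)[C@@H](C=O)C(=C)COCc1ccc(OC)cc1 | intermediate
12 | methyl (5R)-5-(hydroxymethyl)-6-{[(4-methoxybenzyl)oxy]methyl}-4,4-dimethylhept-6-enoate | COC(=O)CCC(C)(C)[C@@H](CO)C(=C)COCc1ccc(OC)cc1 | intermediate
13 | methyl (5R)-5-{[tert-butyl(dimethyl)silyl]oxymethyl}-6-{[(4-methoxybenzyl)oxy]methyl}-4,4-dimethylhept-6-enoate | COC(=O)CCC(C)(C)[C@@H](CO[Si](C)(C)C(C)(C)C)C(=C)COCc1ccc(OC)cc1 | intermediate
14 | (5R)-5-{[tert-butyl(dimethyl)silyl]oxymethyl}-6-{[(4-methoxybenzyl)oxy]methyl}-4,4-dimethylhept-6-enal | O=CCCC(C)(C)[C@@H](CO[Si](C)(C)C(C)(C)C)C(=C)COCc1ccc(OC)cc1 | intermediate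
15 | (5R)-5-{[tert-butyl(dimethyl)silyl]oxymethyl}-6-(hydroxymethyl)-4,4-dimethylhept-6-enal | O=CCCC(C)(C)[C@@H](CO[Si](C)(C)C(C)(C)C)C(=C)CO | intermediate
16 | but-3-enoic acid | C=CCC(=O)O | starting material
17 | (3R)-3-{[tert-butyl(dimethyl)silyl]oxymethyl}-4,4-dimethyl-2-methylidene-7-oxoheptyl but-3-enoate | O=CCCC(C)(C)[C@@H](CO[Si](C)(C)C(C)(C)C)C(=C)COC(=O)CC=C | intermediate
18 | 5-[(2R)-1-{[tert-butyl(dimethyl)silyl]oxy}-3,3-dimethyl-6-oxohexan-2-yl]-3,6-dihydro-2H-pyran-2-one | O=CCCC(C)(C)[C@@H](CO[Si](C)(C)C(C)(C)C)C1=CCC(=O)OC1 | intermediate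
19 | (4R)-5-{[tert-butyl(dimethyl)silyl]oxy}-3,3-dimethyl-4-[6-(trimethylsilyloxy)-2H-pyran-3-yl]pentanal (aldehyde-tethered 2-silyloxy-6H-pyran) | O=CCCC(C)(C)[C@@H](CO[Si](C)(C)C(C)(C)C)C1=CC=C(O[Si](C)(C)C)OC1 | intermediate
20 | 11-{[tert-butyl(dimethyl)silyl]oxymethyl}-7-hydroxy-10,10-dimethyl-2-oxaspiro[5.5]undec-4-en-3-one, (1S,5R,10S) in kaurane numbering | O=C1C=C[C@]2(CO1)[C@@H](O)CCC(C)(C)[C@H]2CO[Si](C)(C)C(C)(C)C | intermediate
21 | C1 acetate of 20 | O=C1C=C[C@]2(CO1)[C@@H](OC(C)=O)CCC(C)(C)[C@H]2CO[Si](C)(C)C(C)(C)C | intermediate
22 | acetaldehyde | CC=O | starting material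
23 | C9 phenylselanyl C8 (1-hydroxyethyl) lactone (selenide aldol; mixture at C8, C9, C15) | CC(O)C1C([Se]c2ccccc2)[C@]3(COC1=O)[C@@H](OC(C)=O)CCC(C)(C)[C@H]3CO[Si](C)(C)C(C)(C)C | intermediate
24 | C8 (1-hydroxyethyl) unsaturated lactone (mixture at C15) | CC(O)C1=C[C@]2(COC1=O)[C@@H](OC(C)=O)CCC(C)(C)[C@H]2CO[Si](C)(C)C(C)(C)C | intermediate
25 | C8 acetyl unsaturated lactone (dienophile) | CC(=O)C1=C[C@]2(COC1=O)[C@@H](OC(C)=O)CCC(C)(C)[C@H]2CO[Si](C)(C)C(C)(C)C | intermediate
26 | (1E,3E)-buta-1,3-diene-1,4-diyl diacetate | CC(=O)O/C=C/C=C/OC(C)=O | starting material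
27 | dilithium (1E,3E)-buta-1,3-diene-1,4-diolate | [Li]O/C=C/C=C/O[Li] | intermediate
28 | (1E,3E)-1,4-bis{[tert-butyl(dimethyl)silyl]oxy}buta-1,3-diene | CC(C)(C)[Si](C)(C)O/C=C/C=C/O[Si](C)(C)C(C)(C)C | intermediate
29 | Diels–Alder adduct (C8 acetyl; C11, C14 OTBS cis to acetyl; C12=C13) | CC(=O)[C@@]12C(=O)OC[C@]3([C@@H](OC(C)=O)CCC(C)(C)[C@H]3CO[Si](C)(C)C(C)(C)C)[C@@H]1[C@@H](O[Si](C)(C)C(C)(C)C)C=C[C@H]2O[Si](C)(C)C(C)(C)C | intermediate
30 | trimethylsilyl enol ether of 29 (C15=C16) | C=C(O[Si](C)(C)C)[C@@]12C(=O)OC[C@]3([C@@H](OC(C)=O)CCC(C)(C)[C@H]3CO[Si](C)(C)C(C)(C)C)[C@@H]1[C@@H](O[Si](C)(C)C(C)(C)C)C=C[C@H]2O[Si](C)(C)C(C)(C)C | intermediate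
31 | C16 bromide of 29 (bromomethyl ketone) | BrCC(=O)[C@@]12C(=O)OC[C@]3([C@@H](OC(C)=O)CCC(C)(C)[C@H]3CO[Si](C)(C)C(C)(C)C)[C@@H]1[C@@H](O[Si](C)(C)C(C)(C)C)C=C[C@H]2O[Si](C)(C)C(C)(C)C | intermediate
32 | tetracyclic 15-ketone with C16 methylene group (C6, C11, C14 OTBS) | C1C(=O)[C@@]23C(=O)OC[C@]4([C@@H](OC(C)=O)CCC(C)(C)[C@H]4CO[Si](C)(C)C(C)(C)C)[C@@H]2[C@@H](O[Si](C)(C)C(C)(C)C)C[C@@H]1[C@H]3O[Si](C)(C)C(C)(C)C | intermediate
33 | C16 (dimethylaminomethyl) ketone (Mannich base; mixture at C16) | CN(C)CC1C(=O)[C@@]23C(=O)OC[C@]4([C@@H](OC(C)=O)CCC(C)(C)[C@H]4CO[Si](C)(C)C(C)(C)C)[C@@H]2[C@@H](O[Si](C)(C)C(C)(C)C)C[C@@H]1[C@H]3O[Si](C)(C)C(C)(C)C | intermediate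
34 | methiodide of 33 | [I-].C[N+](C)(C)CC1C(=O)[C@@]23C(=O)OC[C@]4([C@@H](OC(C)=O)CCC(C)(C)[C@H]4CO[Si](C)(C)C(C)(C)C)[C@@H]2[C@@H](O[Si](C)(C)C(C)(C)C)C[C@@H]1[C@H]3O[Si](C)(C)C(C)(C)C | intermediate
35 | 6,11,14-tris-O-TBS ether of the target | C=C1C(=O)[C@@]23C(=O)OC[C@]4([C@@H](OC(C)=O)CCC(C)(C)[C@H]4CO[Si](C)(C)C(C)(C)C)[C@@H]2[C@@H](O[Si](C)(C)C(C)(C)C)C[C@@H]1[C@H]3O[Si](C)(C)C(C)(C)C | intermediate
36 | CNP0225182.1, (1S,5R,8R,9S,10R,11S,13S,14R) in kaurane numbering | C=C1C(=O)[C@@]23C(=O)OC[C@]4([C@@H](OC(C)=O)CCC(C)(C)[C@H]4CO)[C@@H]2[C@@H](O)C[C@@H]1[C@H]3O | target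

## Step count and least certain steps

Total step count: 19. Longest linear sequence: 18 steps (steps 1–13 and 15–19, from 1); step 14 is a one-step side branch.

**Step 10 (key step).** The most likely failure is loss of chemoselectivity before the C–C bond forms: the silyl triflate/amine pair can also silylate or enolise the aldehyde, and the silyloxypyran can open electrocyclically if the enolisation needs a higher temperature than planned. The second concern is incomplete facial selectivity at C10, because the rotamer in which C4 rather than H5 eclipses C9=C10 is not much higher in energy. The fallback masks the aldehyde as an acylal and uses an oxocarbenium cyclisation. It sets out from 18. Acetic anhydride with catalytic LiBF4 should give the geminal diacetate F1. TBSOTf/Et3N at −78 °C, now without a free aldehyde in the molecule, should convert the lactone into the TBS silyloxypyran acylal F2. Catalytic Me3SiOTf should then ionise the acylal to an acyloxycarbenium ion, which is trapped at C10 through the same chair. This delivers the C1 acetate directly and rejoins the route at 21.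

**Step 2.** The most likely failure is insufficient enantioselectivity or slow alkenyl transfer, because the enone β-carbon is neopentyl and the alkenyl group is α-branched. The fallback separates the asymmetric step from the regiochemical one and sets out from 2 and 3.
- Borylation of 2 (B2pin2, PdCl2(dppf), KOAc) should give the alkenyl pinacol boronate F3.
- Rhodium-catalysed asymmetric conjugate addition ([Rh(OH)(cod)]2, (S)-BINAP, aqueous dioxane) of F3 to 3 should give the (R)-ketone F4.
- Kinetic deprotonation at the less hindered α-carbon (LiN(i-Pr)2, −78 °C) and dehydrogenation of the enolate with N-tert-butylbenzenesulfinimidoyl chloride should give the enone F5, whose only remaining enolisable position is the future C6.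
- Its lithium enolate with 2-(phenylsulfonyl)-3-phenyloxaziridine should give the hydroxy enone F6.
- Pb(OAc)4 cleavage in methanol followed directly by NaBH4/CeCl3 should give the Z-enoate alcohol F7, and silylation the Z-enoate TBS ether F8.
- Conjugate reduction with catalytic [(Ph3P)CuH]6 and PhSiH3 returns to the route at 13.

**Step 15.** The most likely failure is a slow cycloaddition that is overtaken by inverse-demand hetero-Diels–Alder addition to the acyl enone or by decomposition of the diene, since both new bonds form at hindered carbons. The fallback brings in the two oxygens after ring C is closed and sets out from 25.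
- Diels–Alder reaction with the less hindered (E)-buta-1,3-dien-1-yl acetate (ZnCl2, CH2Cl2) should give the C14 acetoxy cycloadduct F9.
- Palladium-catalysed 1,4-elimination of the allylic acetate (Pd(PPh3)4, Et3N, THF, reflux) should give the ring C 1,3-diene F10.
- Photooxygenation (O2, tetraphenylporphyrin, light) from the face carrying H9 and the acetyl group should give the endoperoxide F11, and thiourea reduction the cis-diol F12.
- Silylation (TBSOTf, 2,6-lutidine) returns to the route at 29.

**Step 17.** The most likely failure is 6-endo closure to the bicyclo[2.2.2]octane, or simple reduction of the bromide, because the conjugated α-keto radical overlaps poorly with C13 in the 5-exo geometry. The fallback removes the conjugation and sets out from 31. Reduction with NaBH4/CeCl3 should give the bromohydrin F13 as a mixture at C15. Its sp3 alkyl radical (Bu3SnH, AIBN) should close 5-exo onto C13 in the normal way to give the cyclised alcohol F14. Oxidation with Dess–Martin periodinane returns to the route at 32.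

## Further compounds

F1 | step 10 | geminal diacetate of lactone aldehyde 18 | CC(=O)OC(CCC(C)(C)[C@@H](CO[Si](C)(C)C(C)(C)C)C1=CCC(=O)OC1)OC(C)=O
F2 | step 10 | TBS silyloxypyran acylal | CC(=O)OC(CCC(C)(C)[C@@H](CO[Si](C)(C)C(C)(C)C)C1=CC=C(O[Si](C)(C)C(C)(C)C)OC1)OC(C)=O
F3 | step 2 | 2-{3-[(4-methoxybenzyl)oxy]prop-1-en-2-yl}-4,4,5,5-tetramethyl-1,3,2-dioxaborolane | C=C(COCc1ccc(OC)cc1)B1OC(C)(C)C(C)(C)O1
F4 | step 2 | (3R)-3-{3-[(4-methoxybenzyl)oxy]prop-1-en-2-yl}-4,4-dimethylcyclohexan-1-one | O=C1CCC(C)(C)[C@H](C(=C)COCc2ccc(OC)cc2)C1
F5 | step 2 | 5-{3-[(4-methoxybenzyl)oxy]prop-1-en-2-yl}-4,4-dimethylcyclohex-2-en-1-one (same configuration at the alkenyl-bearing carbon as F4) | O=C1C=CC(C)(C)[C@H](C(=C)COCc2ccc(OC)cc2)C1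
F6 | step 2 | 6-hydroxy derivative of F5 (hydroxyl trans to the alkenyl group) | O=C1C=CC(C)(C)[C@H](C(=C)COCc2ccc(OC)cc2)[C@H]1O
F7 | step 2 | methyl (2Z,5R)-5-(hydroxymethyl)-6-{[(4-methoxybenzyl)oxy]methyl}-4,4-dimethylhepta-2,6-dienoate | COC(=O)/C=C\C(C)(C)[C@@H](CO)C(=C)COCc1ccc(OC)cc1
F8 | step 2 | TBS ether of F7 | COC(=O)/C=C\C(C)(C)[C@@H](CO[Si](C)(C)C(C)(C)C)C(=C)COCc1ccc(OC)cc1
F9 | step 15 | C14 acetoxy cycloadduct (C11 methylene, C12=C13) | CC(=O)[C@@]12C(=O)OC[C@]3([C@@H](OC(C)=O)CCC(C)(C)[C@H]3CO[Si](C)(C)C(C)(C)C)[C@@H]1CC=C[C@H]2OC(C)=O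
F10 | step 15 | ring C 1,3-diene (C11=C12, C13=C14) | CC(=O)[C@@]12C(=O)OC[C@]3([C@@H](OC(C)=O)CCC(C)(C)[C@H]3CO[Si](C)(C)C(C)(C)C)[C@@H]1C=CC=C2
F11 | step 15 | C11,C14 endoperoxide | CC(=O)[C@@]12C(=O)OC[C@]3([C@@H](OC(C)=O)CCC(C)(C)[C@H]3CO[Si](C)(C)C(C)(C)C)[C@@H]1[C@@H]4C=C[C@H]2OO4
F12 | step 15 | C11,C14 cis-diol (desilyl 29) | CC(=O)[C@@]12C(=O)OC[C@]3([C@@H](OC(C)=O)CCC(C)(C)[C@H]3CO[Si](C)(C)C(C)(C)C)[C@@H]1[C@@H](O)C=C[C@H]2O
F13 | step 17 | C15 alcohol of 31 (bromohydrin; mixture at C15) | BrCC(O)[C@@]12C(=O)OC[C@]3([C@@H](OC(C)=O)CCC(C)(C)[C@H]3CO[Si](C)(C)C(C)(C)C)[C@@H]1[C@@H](O[Si](C)(C)C(C)(C)C)C=C[C@H]2O[Si](C)(C)C(C)(C)C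
F14 | step 17 | C15 alcohol of 32 (mixture at C15) | C1C(O)[C@@]23C(=O)OC[C@]4([C@@H](OC(C)=O)CCC(C)(C)[C@H]4CO[Si](C)(C)C(C)(C)C)[C@@H]2[C@@H](O[Si](C)(C)C(C)(C)C)C[C@@H]1[C@H]3O[Si](C)(C)C(C)(C)C
A1 | alternative 1 | ring A cyclohexene carbaldehyde with quaternary C10 | COC(=O)[C@@]1(COCc2ccc(OC)cc2)C=CCC(C)(C)[C@H]1C=O
A2 | alternative 2 | cis-fused methylenecyclobutane photoadduct | C=C1C[C@]2(C(=O)OC[C@]3([C@@H](OC(C)=O)CCC(C)(C)[C@H]3CO[Si](C)(C)C(C)(C)C)[C@@H]2[C@@H](O[Si](C)(C)C(C)(C)C)CC4=O)[C@]14O[Si](C)(C)C(C)(C)C
A3 | alternative 2 | propadiene | C=C=C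
A4 | alternative 3 | tetracyclic 11-ketone with 15-oxo-16-methylene ring D | C=C1C(=O)[C@@]23C(=O)OC[C@]4([C@@H](OC(C)=O)CCC(C)(C)[C@H]4CO[Si](C)(C)C(C)(C)C)[C@@H]2C(=O)C[C@@H]1[C@H]3O[Si](C)(C)C(C)(C)C
A5 | alternative 3 | tributylphosphane | CCCCP(CCCC)CCCC
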